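**Plan**
- Rings are lettered A (3-hydroxyphenyl), B (para-phenylene), C (the ring carrying OH and OAr) and D (hydroquinone). Ring A has its hydroxyl (C3) and the CH2CH2 bridge (C1) in a 1,3 relation, with C6, para to the hydroxyl, bearing only hydrogen; this pattern is what a 1-methoxy-3-siloxybutadiene and a β-alkyl ynoate deliver once the ester is removed.
- Retrosynthesis: cut the three O–CH3 bonds, then put a carboxyl back on C6 of ring A, then cut ring A at C1–C2 and C5–C6 into the siloxy diene and an ynoate.
- The ynoate is cut at C(sp)–CO2Me, at the benzylic CH2–CH2 bond next to ring B, at the diaryl ether C–O bond, and at the ethylene bridge between rings C and D.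
- Forward: rings B, C and D are bought; the C–D bridge is made by Wittig olefination and hydrogenation, ring B is attached by SNAr, its formyl group is grown into the pentynoate chain, and ring A is built last by the cycloaddition.
- The target has no stereocentre; the Wittig E/Z mixture is erased by hydrogenation, and the only selectivity to control is the regiochemistry of the cycloaddition.

Key step: step 9

Remark: HC≡CCH2MgBr is taken as a stock solution in Et2O, prepared beforehand from propargyl bromide and magnesium.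

**Step 1**
Reactants: 1 2,5-dimethoxybenzyl alcohol
Product: 2 (2,5-dimethoxybenzyl)triphenylphosphonium bromide
Conditions: PPh3·HBr, MeCN, reflux
Reagents that add atoms: triphenylphosphine hydrobromide, Br.c1ccc(cc1)P(c1ccccc1)c1ccccc1
Why: Electron-rich benzylic alcohols are converted directly into benzyltriphenylphosphonium bromides by PPh3·HBr, the protonated hydroxyl being displaced by the phosphine (phosphonium salt formation).

**Step 2**
Reactants: 2 (2,5-dimethoxybenzyl)triphenylphosphonium bromide; 3 3-(benzyloxy)-4-methoxybenzaldehyde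
Product: 5 2-(benzyloxy)-4-[2-(2,5-dimethoxyphenyl)ethenyl]-1-methoxybenzene (E/Z mixture), via phosphonium ylide 4 (not isolated)
Conditions: KOtBu, THF, 0 °C; then 3, 0 °C to rt
Reagents that add atoms: none
Why: Wittig olefination of a semi-stabilised benzylic ylide with an aromatic aldehyde is dependable, and the alkene geometry is irrelevant because the double bond is saturated in the next step.

**Step 3**
Reactants: 5 2-(benzyloxy)-4-[2-(2,5-dimethoxyphenyl)ethenyl]-1-methoxybenzene
Product: 6 5-[2-(2,5-dimethoxyphenyl)ethyl]-2-methoxyphenol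
Conditions: H2 (1 atm), 10% Pd/C, EtOAc/EtOH, rt
Reagents that add atoms: none
Why: Catalytic hydrogenation over Pd/C should saturate the stilbene and hydrogenolyse the benzyl ether in one operation, leaving the aryl methyl ethers untouched.

**Step 4**
Reactants: 6 5-[2-(2,5-dimethoxyphenyl)ethyl]-2-methoxyphenol; 7 4-fluorobenzaldehyde
Product: 8 4-{5-[2-(2,5-dimethoxyphenyl)ethyl]-2-methoxyphenoxy}benzaldehyde
Conditions: K2CO3, DMF, 140 °C
Reagents that add atoms: none
Why: Nucleophilic aromatic substitution (SNAr), in which the para-formyl group activates the fluoride towards displacement by the guaiacol-type phenol under carbonate base, the usual entry to diaryl ethers of the bibenzyl family.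

**Step 5**
Reactants: 8 4-{5-[2-(2,5-dimethoxyphenyl)ethyl]-2-methoxyphenoxy}benzaldehyde
Product: 9 (4-{5-[2-(2,5-dimethoxyphenyl)ethyl]-2-methoxyphenoxy}phenyl)methanol
Conditions: NaBH4, MeOH/THF, 0 °C
Reagents that add atoms: none
Why: Hydride reduction of an aryl aldehyde by NaBH4 is clean, and the molecule holds no other reducible group.

**Step 6**
Reactants: 9 (4-{5-[2-(2,5-dimethoxyphenyl)ethyl]-2-methoxyphenoxy}phenyl)methanol
Product: 10 2-[4-(bromomethyl)phenoxy]-4-[2-(2,5-dimethoxyphenyl)ethyl]-1-methoxybenzene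
Conditions: PBr3, CH2Cl2, 0 °C
Reagents that add atoms: phosphorus tribromide, BrP(Br)Br
Why: PBr3 converts a primary benzylic alcohol into the bromide through its phosphite ester and SN2 attack of bromide, conditions under which aryl ethers are inert; the bromide is used without storage.

**Step 7**
Reactants: 10 2-[4-(bromomethyl)phenoxy]-4-[2-(2,5-dimethoxyphenyl)ethyl]-1-methoxybenzene
Product: 11 2-[4-(but-3-yn-1-yl)phenoxy]-4-[2-(2,5-dimethoxyphenyl)ethyl]-1-methoxybenzene
Conditions: HC≡CCH2MgBr, Et2O/THF, 0 °C to reflux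
Reagents that add atoms: propargylmagnesium bromide, C#CC[Mg]Br
Why: Alkylation of the propargyl/allenyl Grignard reagent by a benzylic bromide proceeds through the allenyl form with propargylic transposition (SE2′) and should give the terminal homopropargyl arene.

**Step 8**
Reactants: 11 2-[4-(but-3-yn-1-yl)phenoxy]-4-[2-(2,5-dimethoxyphenyl)ethyl]-1-methoxybenzene
Product: 13 methyl 5-(4-{5-[2-(2,5-dimethoxyphenyl)ethyl]-2-methoxyphenoxy}phenyl)pent-2-ynoate, via lithium acetylide 12 (not isolated)
Conditions: n-BuLi, THF, −78 °C; then ClCO2Me, −78 to 0 °C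
Reagents that add atoms: methyl chloroformate, COC(=O)Cl
Why: Deprotonation of the terminal alkyne and C-acylation of the acetylide with a chloroformate is the standard alkynoate synthesis, and at −78 °C the alkyne C–H is far more acidic than any aryl or benzylic position.

**Step 9**
Reactants: 13 methyl 5-(4-{5-[2-(2,5-dimethoxyphenyl)ethyl]-2-methoxyphenoxy}phenyl)pent-2-ynoate; 14 (E)-1-methoxy-3-(trimethylsilyloxy)buta-1,3-diene
Product: 17 methyl 2-[2-(4-{5-[2-(2,5-dimethoxyphenyl)ethyl]-2-methoxyphenoxy}phenyl)ethyl]-4-hydroxybenzoate, via cyclohexadiene cycloadduct 15 (not isolated), via aryl trimethylsilyl ether 16 (not isolated)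
Conditions: 14 (3 equiv), PhMe, 140 °C, sealed tube; then 1 M HCl, THF, rt
Reagents that add atoms: none
Why: The electron-rich 1-methoxy-3-siloxy diene and the ester-polarised alkyne should combine in a concerted, asynchronous normal-electron-demand [4+2] cycloaddition (Diels–Alder reaction of a Danishefsky-type diene with an acetylenic ester), the diene CH2 terminus with its large HOMO coefficient bonding to the alkyl-bearing β-carbon of the ynoate and the methoxy-bearing terminus to the α-carbon. Ring A is thereby closed intermolecularly as a six-membered carbocycle through two new C–C bonds, giving cyclohexa-1,4-diene 15, whose doubly allylic methoxy group leaves as methanol by 1,4-elimination to give arene 16, after which dilute acid removes the silyl group. No stereocentre results, because the single sp3 methoxy carbon of 15 is destroyed on aromatisation. The step needs regioselectivity, which the matched push–pull polarisation of the two partners secures, so that the siloxy carbon ends up two ring atoms from the bridge-bearing carbon and para to the ester. It also needs chemoselectivity, which follows from the ynoate being the only electron-poor π-bond in 13 while the anisole-type rings are inert to the diene.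

**Step 10**
Reactants: 17 methyl 2-[2-(4-{5-[2-(2,5-dimethoxyphenyl)ethyl]-2-methoxyphenoxy}phenyl)ethyl]-4-hydroxybenzoate
Product: 18 2-[2-(4-{5-[2-(2,5-dimethoxyphenyl)ethyl]-2-methoxyphenoxy}phenyl)ethyl]-4-hydroxybenzoic acid
Conditions: KOH, MeOH/H2O, reflux; then 2 M HCl
Reagents that add atoms: potassium hydroxide, [K+].[OH-]
Why: Saponification of a methyl benzoate by acyl–oxygen cleavage, run at reflux because the para-phenoxide and the ortho-alkyl group slow hydroxide attack; the ether linkages are stable to base.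

**Step 11**
Reactants: 18 2-[2-(4-{5-[2-(2,5-dimethoxyphenyl)ethyl]-2-methoxyphenoxy}phenyl)ethyl]-4-hydroxybenzoic acid
Product: 19 3-[2-(4-{5-[2-(2,5-dimethoxyphenyl)ethyl]-2-methoxyphenoxy}phenyl)ethyl]phenol
Conditions: Cu2O (cat.), 1,10-phenanthroline, NMP/quinoline, 170 °C, N2
Reagents that add atoms: none
Why: Copper-catalysed protodecarboxylation of a benzoic acid, favoured here because the para-hydroxyl and the ortho-alkyl group make the ipso carbon electron-rich and twist the carboxyl out of conjugation.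

**Step 12**
Reactants: 19 3-[2-(4-{5-[2-(2,5-dimethoxyphenyl)ethyl]-2-methoxyphenoxy}phenyl)ethyl]phenol
Product: 20 2-{2-[4-hydroxy-3-(4-[2-(3-hydroxyphenyl)ethyl]phenoxy)phenyl]ethyl}benzene-1,4-diol (CNP0300581.0)
Conditions: BBr3, CH2Cl2, −78 °C to rt; then H2O (degassed)
Reagents that add atoms: none
Why: BBr3 cleaves aryl methyl ethers by Lewis acid complexation and SN2 attack of bromide on the methyl group, whereas the diaryl ether and the CH2CH2 bridges are not attacked; the degassed work-up protects the hydroquinone from air oxidation.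

**Compound list**
1 | 2,5-dimethoxybenzyl alcohol | COc1ccc(OC)c(CO)c1 | starting material
2 | (2,5-dimethoxybenzyl)triphenylphosphonium bromide | COc1ccc(OC)c(C[P+](c2ccccc2)(c2ccccc2)c2ccccc2)c1.[Br-] | intermediate
3 | 3-(benzyloxy)-4-methoxybenzaldehyde | COc1ccc(C=O)cc1OCc1ccccc1 | starting material
4 | (2,5-dimethoxybenzylidene)triphenylphosphorane (ylide) | COc1ccc(OC)c(C=P(c2ccccc2)(c2ccccc2)c2ccccc2)c1 | intermediate
5 | 2-(benzyloxy)-4-[2-(2,5-dimethoxyphenyl)ethenyl]-1-methoxybenzene (E/Z mixture, geometry not specified) | COc1ccc(C=Cc2cc(OC)ccc2OC)cc1OCc1ccccc1 | intermediate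
6 | 5-[2-(2,5-dimethoxyphenyl)ethyl]-2-methoxyphenol | COc1ccc(CCc2cc(OC)ccc2OC)cc1O | intermediate
7 | 4-fluorobenzaldehyde | O=Cc1ccc(F)cc1 | starting material
8 | 4-{5-[2-(2,5-dimethoxyphenyl)ethyl]-2-methoxyphenoxy}benzaldehyde | COc1ccc(CCc2cc(OC)ccc2OC)cc1Oc1ccc(C=O)cc1 | intermediate
9 | (4-{5-[2-(2,5-dimethoxyphenyl)ethyl]-2-methoxyphenoxy}phenyl)methanol | COc1ccc(CCc2cc(OC)ccc2OC)cc1Oc1ccc(CO)cc1 | intermediate
10 | 2-[4-(bromomethyl)phenoxy]-4-[2-(2,5-dimethoxyphenyl)ethyl]-1-methoxybenzene | COc1ccc(CCc2cc(OC)ccc2OC)cc1Oc1ccc(CBr)cc1 | intermediate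
11 | 2-[4-(but-3-yn-1-yl)phenoxy]-4-[2-(2,5-dimethoxyphenyl)ethyl]-1-methoxybenzene | C#CCCc1ccc(Oc2cc(CCc3cc(OC)ccc3OC)ccc2OC)cc1 | intermediate
12 | lithium acetylide of 11 | [Li]C#CCCc1ccc(Oc2cc(CCc3cc(OC)ccc3OC)ccc2OC)cc1 | intermediate
13 | methyl 5-(4-{5-[2-(2,5-dimethoxyphenyl)ethyl]-2-methoxyphenoxy}phenyl)pent-2-ynoate | COC(=O)C#CCCc1ccc(Oc2cc(CCc3cc(OC)ccc3OC)ccc2OC)cc1 | intermediate
14 | (E)-1-methoxy-3-(trimethylsilyloxy)buta-1,3-diene | CO/C=C/C(=C)O[Si](C)(C)C | starting material
15 | methyl 2-[2-(4-{5-[2-(2,5-dimethoxyphenyl)ethyl]-2-methoxyphenoxy}phenyl)ethyl]-6-methoxy-4-(trimethylsilyloxy)cyclohexa-1,4-diene-1-carboxylate (racemic) | COC(=O)C1=C(CCc2ccc(Oc3cc(CCc4cc(OC)ccc4OC)ccc3OC)cc2)CC(O[Si](C)(C)C)=CC1OC | intermediate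
16 | methyl 2-[2-(4-{5-[2-(2,5-dimethoxyphenyl)ethyl]-2-methoxyphenoxy}phenyl)ethyl]-4-(trimethylsilyloxy)benzoate | COC(=O)c1ccc(O[Si](C)(C)C)cc1CCc1ccc(Oc2cc(CCc3cc(OC)ccc3OC)ccc2OC)cc1 | intermediate
17 | methyl 2-[2-(4-{5-[2-(2,5-dimethoxyphenyl)ethyl]-2-methoxyphenoxy}phenyl)ethyl]-4-hydroxybenzoate | COC(=O)c1ccc(O)cc1CCc1ccc(Oc2cc(CCc3cc(OC)ccc3OC)ccc2OC)cc1 | intermediate
18 | 2-[2-(4-{5-[2-(2,5-dimethoxyphenyl)ethyl]-2-methoxyphenoxy}phenyl)ethyl]-4-hydroxybenzoic acid | OC(=O)c1ccc(O)cc1CCc1ccc(Oc2cc(CCc3cc(OC)ccc3OC)ccc2OC)cc1 | intermediate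
19 | 3-[2-(4-{5-[2-(2,5-dimethoxyphenyl)ethyl]-2-methoxyphenoxy}phenyl)ethyl]phenol | Oc1cccc(CCc2ccc(Oc3cc(CCc4cc(OC)ccc4OC)ccc3OC)cc2)c1 | intermediate
20 | 2-{2-[4-hydroxy-3-(4-[2-(3-hydroxyphenyl)ethyl]phenoxy)phenyl]ethyl}benzene-1,4-diol (CNP0300581.0) | Oc1cccc(CCc2ccc(Oc3cc(CCc4cc(O)ccc4O)ccc3O)cc2)c1 | target

**Step count**
Total: 12 steps. Longest linear sequence: 12 steps, from 1 to 20.

**Steps most likely to fail**

Step 9. The β-alkyl ynoate is a sluggish dienophile, so thermal oligomerisation and adventitious hydrolysis of the diene may outpace the cycloaddition and leave 13 unreacted. The fallback changes the activating group from ester to aldehyde and sets out from alkyne 11. Lithiation (n-BuLi, THF, −78 °C) and formylation with DMF should give 5-(4-{5-[2-(2,5-dimethoxyphenyl)ethyl]-2-methoxyphenoxy}phenyl)pent-2-ynal F1. This far more reactive dienophile should add diene 14 with the same regiochemistry in toluene at 60–80 °C to give the cyclohexadiene carbaldehyde cycloadduct F2, which loses methanol to the 4-(trimethylsilyloxy)benzaldehyde F3; neither is isolated. Dilute HCl then frees 2-[2-(4-{5-[2-(2,5-dimethoxyphenyl)ethyl]-2-methoxyphenoxy}phenyl)ethyl]-4-hydroxybenzaldehyde F4. Oxidation of F4 with Ag2O in aqueous NaOH/EtOH, followed by acidification, comes back to the route at acid 18.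

Step 11. Extrusion of CO2 may stay incomplete, and the electron-rich phenol may darken by oxidation during prolonged heating at 170 °C. The fallback moves the loss of CO2 into the final deprotection and replaces copper catalysis by a protic medium. It sets out from acid 18, which is heated in molten pyridinium chloride (190–200 °C, N2). Ipso-protonation of the 4-hydroxybenzoic acid should expel CO2 while chloride cleaves the three methyl ethers, and the sequence comes back to the route at target 20. No new compound is made on this detour (entry F0).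

Step 7. Transfer of the allenyl instead of the propargyl terminus and Wurtz-type homocoupling of the benzylic bromide may erode the alkylation. The fallback uses a silyl-capped propargyl anion, which cannot deliver an allene, and sets out from bromide 10. Alkylation of 3-lithio-1-(trimethylsilyl)propyne (from 1-(trimethylsilyl)propyne and n-BuLi, THF, −78 °C) with 10 should give [4-(4-{5-[2-(2,5-dimethoxyphenyl)ethyl]-2-methoxyphenoxy}phenyl)but-1-yn-1-yl]trimethylsilane F5. Desilylation of F5 with K2CO3 in MeOH comes back to the route at alkyne 11.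

**Further compounds**
F1 | step 9 | 5-(4-{5-[2-(2,5-dimethoxyphenyl)ethyl]-2-methoxyphenoxy}phenyl)pent-2-ynal | O=CC#CCCc1ccc(Oc2cc(CCc3cc(OC)ccc3OC)ccc2OC)cc1
F2 | step 9 | 2-[2-(4-{5-[2-(2,5-dimethoxyphenyl)ethyl]-2-methoxyphenoxy}phenyl)ethyl]-6-methoxy-4-(trimethylsilyloxy)cyclohexa-1,4-diene-1-carbaldehyde (racemic) | O=CC1=C(CCc2ccc(Oc3cc(CCc4cc(OC)ccc4OC)ccc3OC)cc2)CC(O[Si](C)(C)C)=CC1OC
F3 | step 9 | 2-[2-(4-{5-[2-(2,5-dimethoxyphenyl)ethyl]-2-methoxyphenoxy}phenyl)ethyl]-4-(trimethylsilyloxy)benzaldehyde | O=Cc1ccc(O[Si](C)(C)C)cc1CCc1ccc(Oc2cc(CCc3cc(OC)ccc3OC)ccc2OC)cc1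
F4 | step 9 | 2-[2-(4-{5-[2-(2,5-dimethoxyphenyl)ethyl]-2-methoxyphenoxy}phenyl)ethyl]-4-hydroxybenzaldehyde | O=Cc1ccc(O)cc1CCc1ccc(Oc2cc(CCc3cc(OC)ccc3OC)ccc2OC)cc1
F0 | step 11 | none | none
F5 | step 7 | [4-(4-{5-[2-(2,5-dimethoxyphenyl)ethyl]-2-methoxyphenoxy}phenyl)but-1-yn-1-yl]trimethylsilane | C[Si](C)(C)C#CCCc1ccc(Oc2cc(CCc3cc(OC)ccc3OC)ccc2OC)cc1
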